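The route rests on cutting the two aryl C1′–Cβ bonds of the identical (E)-caffeoyl arms on O3 and O5 of the cyclohexane ring. One palladium-catalysed double Heck arylation joins two molecules of acetonide-protected 4-iodocatechol to the CH2 termini of a bis-acrylate and sets both E alkenes at once. The bis-acrylate is tert-butyl quinate carrying acrylates on O3 and O5, a tert-butyl succinate on O4 and a free tertiary O1–H. Its four stereocentres come unchanged from (−)-quinic acid. O4 is singled out beforehand by sterically controlled 3,5-bis-silylation. Aqueous trifluoroacetic acid finally removes all four acid-labile groups together.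

Key step: step 8

Remark: IUPAC quinic acid numbering is used. C1 carries OH and the carboxyl carbon, O3 is the axial hydroxyl cis to O4, and O5 is the equatorial hydroxyl trans to O4. In every quinate below, C3 and C5 are R, O1, O3 and O4 lie on one ring face, and O5 and the carboxyl carbon lie on the other, exactly as in 1. This is what "configuration of 1" means.

Step 1
Reactants: 1 (−)-quinic acid
Product: 2 tert-butyl quinate (tert-butyl 1,3,4,5-tetrahydroxycyclohexane-1-carboxylate, configuration of 1)
Conditions: O-tert-butyl-N,N'-diisopropylisourea (3 equiv), DMF, 45 °C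
Reagents that add atoms: O-tert-butyl-N,N'-diisopropylisourea, CC(C)N=C(NC(C)C)OC(C)(C)C
Why: Isourea esterification: only the carboxylic acid is acidic enough to protonate the isourea, whose tert-butyl group then passes to the carboxylate, so the four hydroxyls and all stereocentres should stay untouched.

Step 2
Reactants: 2 tert-butyl quinate
Product: 3 tert-butyl 3,5-bis-O-(tert-butyldimethylsilyl)quinate (O1–H and O4–H free, configuration of 1)
Conditions: TBSCl (2.2 equiv), imidazole (4.5 equiv), DMF, 0 °C to rt
Reagents that add atoms: tert-butyldimethylsilyl chloride, CC(C)(C)[Si](C)(C)Cl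
Why: Sterically controlled silyl ether formation: O3 and O5 each adjoin a ring CH2, whereas O4 is wedged between two oxygenated carbons and O1 is tertiary, a preference that is well established for the methyl ester of 1 with the same reagent.

Step 3
Reactants: 3 tert-butyl 3,5-bis-O-(tert-butyldimethylsilyl)quinate; 4 mono-tert-butyl succinate (4-tert-butoxy-4-oxobutanoic acid, 1.8 equiv)
Product: 5 tert-butyl 3,5-bis-O-(tert-butyldimethylsilyl)-4-O-(4-tert-butoxy-4-oxobutanoyl)quinate (configuration of 1)
Conditions: DCC (1.8 equiv), DMAP (0.5 equiv), CH2Cl2, 0 °C to rt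
Reagents that add atoms: none
Why: Steglich esterification: the acylpyridinium ion formed from 4 should reach the only secondary hydroxyl left, equatorial O4, while the tertiary O1–H next to the ester stays inert and the weakly basic medium gives no reason for silyl migration.

Step 4
Reactants: 5 tert-butyl 3,5-bis-O-(tert-butyldimethylsilyl)-4-O-(4-tert-butoxy-4-oxobutanoyl)quinate
Product: 6 tert-butyl 4-O-(4-tert-butoxy-4-oxobutanoyl)quinate (O1–H, O3–H and O5–H free, configuration of 1)
Conditions: HF·pyridine, extra pyridine, THF, 0 °C to rt (plastic vessel); pH 6–7 phosphate buffer work-up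
Reagents that add atoms: none
Why: Fluoride-driven desilylation in a mildly acidic buffer breaks only Si–O bonds, spares both tert-butyl esters and avoids the alkoxide that would let the O4 succinate wander to O3 or O5.

Step 5
Reactants: 6 tert-butyl 4-O-(4-tert-butoxy-4-oxobutanoyl)quinate; 7 acryloyl chloride (2.5 equiv)
Product: 8 tert-butyl 3,5-di-O-acryloyl-4-O-(4-tert-butoxy-4-oxobutanoyl)quinate (O1–H free, configuration of 1)
Conditions: iPr2NEt (3 equiv), DMAP (0.1 equiv), BHT (trace), CH2Cl2, −20 to 0 °C
Reagents that add atoms: none
Why: Acyl chloride esterification with nucleophilic catalysis by DMAP: the small, very reactive acyl chloride should cap equatorial O5 and axial O3 at low temperature faster than the succinate can migrate, and the limited excess leaves tertiary O1–H free.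

Step 6
Reactants: 9 catechol
Product: 10 2,2-dimethyl-1,3-benzodioxole
Conditions: 2,2-dimethoxypropane, TsOH·H2O (cat.), toluene, reflux with continuous removal of MeOH
Reagents that add atoms: 2,2-dimethoxypropane, COC(C)(C)OC
Why: Acid-catalysed transketalisation, driven by removal of methanol, closes the five-membered 1,3-benzodioxole ring on the two adjacent phenols.

Step 7
Reactants: 10 2,2-dimethyl-1,3-benzodioxole
Product: 11 5-iodo-2,2-dimethyl-1,3-benzodioxole
Conditions: NIS (1.05 equiv), TFA (cat.), dry MeCN, rt, dark
Reagents that add atoms: N-iodosuccinimide, O=C1CCC(=O)N1I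
Why: Electrophilic aromatic iodination: acid-activated NIS attacks para to a ring oxygen, and C5 and C6 are equivalent by symmetry while C4 and C7 are more crowded, so one mono-iodide should result.

Step 8
Reactants: 8 tert-butyl 3,5-di-O-acryloyl-4-O-(4-tert-butoxy-4-oxobutanoyl)quinate; 11 5-iodo-2,2-dimethyl-1,3-benzodioxole (2.6 equiv)
Product: 12 tert-butyl 3,5-bis-O-[(E)-3-(2,2-dimethyl-1,3-benzodioxol-5-yl)acryloyl]-4-O-(4-tert-butoxy-4-oxobutanoyl)quinate (configuration of 1, both alkenes E)
Conditions: Pd(OAc)2 (10 mol %), n-Bu4NCl (2 equiv), NaHCO3 (5 equiv), BHT (trace), degassed DMF, 60–65 °C, argon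
Reagents that add atoms: none
Why: This is a Mizoroki–Heck reaction, the standard arylation of acrylate esters by aryl iodides: Pd(OAc)2 is reduced in the flask to zerovalent palladium, which inserts into the carbon–iodine bond of 11, the arylpalladium species adds syn across an acrylate C=C with the aryl group going to the CH2 terminus, and after bond rotation syn β-hydride elimination releases the cinnamate while NaHCO3 takes up hydrogen iodide and frees the catalyst. The cycle then repeats at the other acrylate, so both aryl C1′–Cβ bonds are made in one flask. No ring is closed and no stereocentre is created, and the four ring stereocentres are safe because no ring C–O or C–H bond takes part. Terminal regioselectivity is required and is secured by the polarisation of the acrylate and the low steric demand of its CH2 end, and the required E geometry follows from the least strained conformer in the syn elimination. Both arms must react alike, which holds because the O3 and O5 acrylates are electronically identical and point away from the ring, and the esters and O1–H must survive, which the reactive iodide (moderate temperature, no phosphine) and the weak, poorly soluble base allow. Excess 11 should drive both arms to completion and BHT should hold back radical polymerisation.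

Step 9
Reactants: 12 tert-butyl 3,5-bis-O-[(E)-3-(2,2-dimethyl-1,3-benzodioxol-5-yl)acryloyl]-4-O-(4-tert-butoxy-4-oxobutanoyl)quinate
Product: 13 3,5-di-O-[(E)-caffeoyl]-4-O-succinylquinic acid (CNP0133919.1, configuration of 1)
Conditions: TFA/H2O (9:1), 0 °C to rt; evaporation, reversed-phase chromatography
Reagents that add atoms: none
Why: Acidolysis: the tert-butyl esters leave by alkyl–oxygen cleavage and the aryl ketals hydrolyse under the same conditions, whereas the cinnamate and succinate esters, the E alkenes and the ring stereocentres are inert to acid, and with O3, O4 and O5 all acylated no acyl shift is open.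

Compound list
1 | (−)-quinic acid | O[C@H]1[C@H](O)C[C@](O)(C(=O)O)C[C@H]1O | starting material
2 | tert-butyl quinate | O[C@H]1[C@H](O)C[C@](O)(C(=O)OC(C)(C)C)C[C@H]1O | intermediate
3 | tert-butyl 3,5-bis-O-(tert-butyldimethylsilyl)quinate | O[C@H]1[C@H](O[Si](C)(C)C(C)(C)C)C[C@](O)(C(=O)OC(C)(C)C)C[C@H]1O[Si](C)(C)C(C)(C)C | intermediate
4 | mono-tert-butyl succinate (4-tert-butoxy-4-oxobutanoic acid) | OC(=O)CCC(=O)OC(C)(C)C | starting material
5 | tert-butyl 3,5-bis-O-(tert-butyldimethylsilyl)-4-O-(4-tert-butoxy-4-oxobutanoyl)quinate | CC(C)(C)OC(=O)CCC(=O)O[C@H]1[C@H](O[Si](C)(C)C(C)(C)C)C[C@](O)(C(=O)OC(C)(C)C)C[C@H]1O[Si](C)(C)C(C)(C)C | intermediate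
6 | tert-butyl 4-O-(4-tert-butoxy-4-oxobutanoyl)quinate | CC(C)(C)OC(=O)CCC(=O)O[C@H]1[C@H](O)C[C@](O)(C(=O)OC(C)(C)C)C[C@H]1O | intermediate
7 | acryloyl chloride | C=CC(=O)Cl | starting material
8 | tert-butyl 3,5-di-O-acryloyl-4-O-(4-tert-butoxy-4-oxobutanoyl)quinate | CC(C)(C)OC(=O)CCC(=O)O[C@H]1[C@H](OC(=O)C=C)C[C@](O)(C(=O)OC(C)(C)C)C[C@H]1OC(=O)C=C | intermediate
9 | catechol | Oc1ccccc1O | starting material
10 | 2,2-dimethyl-1,3-benzodioxole | CC1(C)Oc2ccccc2O1 | intermediate
11 | 5-iodo-2,2-dimethyl-1,3-benzodioxole | CC1(C)Oc2ccc(I)cc2O1 | intermediate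
12 | tert-butyl 3,5-bis-O-[(E)-3-(2,2-dimethyl-1,3-benzodioxol-5-yl)acryloyl]-4-O-(4-tert-butoxy-4-oxobutanoyl)quinate | CC(C)(C)OC(=O)CCC(=O)O[C@H]1[C@H](OC(=O)/C=C/c2ccc3OC(C)(C)Oc3c2)C[C@](O)(C(=O)OC(C)(C)C)C[C@H]1OC(=O)/C=C/c1ccc2OC(C)(C)Oc2c1 | intermediate
13 | 3,5-di-O-[(E)-caffeoyl]-4-O-succinylquinic acid | O=C(O)CCC(=O)O[C@H]1[C@H](OC(=O)/C=C/c2ccc(O)c(O)c2)C[C@](O)(C(=O)O)C[C@H]1OC(=O)/C=C/c1ccc(O)c(O)c1 | target

Total step count: 9. Longest linear sequence: 7 (steps 1, 2, 3, 4, 5, 8, 9).

Steps most likely to fail

Step 8. The coupling may stall after the first arm as palladium black settles out, since the electron-rich iodide adds slowly. The acrylates may polymerise on heating, or a finished cinnamate may be arylated a second time. The fallback sets out from 11 and 6 and comes back at 12. It makes the aryl–vinyl bond away from the quinate. Iodide 11 is coupled with acrylic acid (Pd(OAc)2, P(o-tolyl)3, Et3N, MeCN, 80 °C) to give (E)-3-(2,2-dimethyl-1,3-benzodioxol-5-yl)prop-2-enoic acid F1. Triol 6 is then acylated at O3 and O5 with F1 (DCC, DMAP, CH2Cl2, rt). This is the classical O-acylation route to caffeoylquinates, and it leaves out steps 5 and 8.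

Step 5. The amine base may shift the succinyl group from O4 to a neighbouring free hydroxyl before acylation is complete. Acylation at axial O3 may lag, O1 may be over-acylated, or the acrylate may polymerise or take up the amine by conjugate addition. The fallback sets out from 6 and comes back at 8, and it uses a masked acrylate. Triol 6 is acylated with 3-chloropropanoyl chloride in CH2Cl2/pyridine at 0 °C, where the base is weak and no alkene is present. This gives tert-butyl 3,5-bis-O-(3-chloropropanoyl)-4-O-(4-tert-butoxy-4-oxobutanoyl)quinate F2. Only then, with no secondary hydroxyl left to accept a migrating acyl group, does Et3N in CH2Cl2 eliminate hydrogen chloride twice (E1cB) to unveil both acrylates.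

Step 3. Acylation in the pocket between the two silyl ethers may be slow. The activated acid could then rearrange to the N-acylurea, or tertiary O1 could start to compete. The fallback sets out from 2 and 4 and comes back at 6. It drops the silyl detour (steps 2–4) in favour of catalyst-directed acylation. Acid 4 is converted under neutral conditions with 1-chloro-N,N,2-trimethylprop-1-en-1-amine in CH2Cl2 into tert-butyl 4-chloro-4-oxobutanoate F3. Tetraol 2 is then treated with F3 (1.1 equiv), 2-aminoethyl diphenylborinate (10 mol %) and iPr2NEt in MeCN at rt. The borinate binds the cis-3,4-diol and activates its equatorial oxygen, O4. This is the selectivity known for the axial/equatorial/equatorial triol pattern of pyranosides, which 2 shares.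

Further compounds
F1 | step 8 | (E)-3-(2,2-dimethyl-1,3-benzodioxol-5-yl)prop-2-enoic acid | OC(=O)/C=C/c1ccc2OC(C)(C)Oc2c1
F2 | step 5 | tert-butyl 3,5-bis-O-(3-chloropropanoyl)-4-O-(4-tert-butoxy-4-oxobutanoyl)quinate | CC(C)(C)OC(=O)CCC(=O)O[C@H]1[C@H](OC(=O)CCCl)C[C@](O)(C(=O)OC(C)(C)C)C[C@H]1OC(=O)CCCl
F3 | step 3 | tert-butyl 4-chloro-4-oxobutanoate | CC(C)(C)OC(=O)CCC(=O)Cl
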